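**Plan**

Target numbering used below: ring C1 (stereocentre), C2, C3=C4(Me), C5, C6, C7=C8(CO2H), C9, C10, C11=C12(Me), C13, C14; side chain C15(Me)=C16–C17–C18=C19Me2.
Retrosynthesis cuts, in order, the ring bond C13–C14, then C1–C14 (Claisen), C1–C2 (alkenyl–allyl coupling) and C7=C8 (Wittig).
Enabling feature: C13 is the CH2 end of the E-2-methylallyl unit C11=C12(Me)–C13, and C14 is the CH2 on C1 that an acetate Claisen unit delivers as CH2–CO2H. Both ends are electrophile precursors (allylic acetate, redox-active ester) and are joined reductively at nickel with loss of CO2, so no activating group stays on the 14-membered ring.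
Forward: alkyne 5 (C1, C15–C19), the nerol-derived aldehyde 14 (C2–C7) and ylide 11 (C8–C13) are joined at C7=C8, then at C1–C2; a Johnson–Claisen rearrangement adds C14; the ring is closed last at C13–C14.
Stereochemistry: C1 by chair 1,3-chirality transfer from the (S)-carbinol C16 (Brown allylation); 3Z from nerol; 7E from the stabilised Wittig; 11E from SeO2 oxidation of the E-methyl; 15E from the Claisen chair; the E C1=C15 olefin of the Claisen substrate from syn carboalumination.

Key step: step 14

Assumption: (−)-Ipc2B(allyl) delivers allyl to the Si face of the ynal, as it does with other aldehydes, giving the (S)-carbinol; if the sense were opposite, the enantiomeric reagent would be used.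

**Route**

Step 1
Reactants: 1 3-(trimethylsilyl)prop-2-ynal
Product: 3 (S)-1-(trimethylsilyl)hex-5-en-1-yn-3-ol, via borinate 2 (not isolated)
Conditions: (−)-Ipc2B(allyl) (1.2 equiv), Et2O, −78 °C; then NaBO3·4H2O, THF/H2O, 23 °C
Reagents that add atoms: (−)-B-allyldiisopinocampheylborane, C=CCB([C@@H]1C[C@@H]2C[C@H]([C@H]1C)C2(C)C)[C@@H]1C[C@@H]2C[C@H]([C@H]1C)C2(C)C
Why: Brown asymmetric allylboration through a closed chair transition state in which the isopinocampheyl groups direct allyl to the Si face of the aldehyde, which sets the (S)-carbinol (later C16), and mild perborate oxidation frees the alcohol without cleaving the alkynylsilane.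

Step 2
Reactants: 3 (S)-1-(trimethylsilyl)hex-5-en-1-yn-3-ol
Product: 4 (S)-6-methyl-1-(trimethylsilyl)hept-5-en-1-yn-3-ol
Conditions: 2-methylbut-2-ene (excess), second-generation Grubbs catalyst (3 mol%), CH2Cl2, 40 °C
Reagents that add atoms: 2-methylbut-2-ene, CC=C(C)C
Why: Olefin cross-metathesis of the monosubstituted alkene with excess 2-methylbut-2-ene is the standard route to a prenyl terminus, the silyl-capped alkyne being too hindered for enyne metathesis and the stereocentre not being involved.

Step 3
Reactants: 4 (S)-6-methyl-1-(trimethylsilyl)hept-5-en-1-yn-3-ol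
Product: 5 (S)-6-methylhept-5-en-1-yn-3-ol
Conditions: K2CO3 (0.2 equiv), MeOH, 23 °C
Reagents that add atoms: none
Why: Methanolysis of the alkynyl C–Si bond (protodesilylation) should free the terminal alkyne needed for carbometalation without touching the carbinol centre.

Step 4
Reactants: 6 5-bromo-2-methylpent-2-ene
Product: 7 (E)-5-bromo-2-methylpent-2-en-1-ol
Conditions: SeO2 (0.3 equiv), t-BuOOH (2 equiv), CH2Cl2, 23 °C
Reagents that add atoms: tert-butyl hydroperoxide, CC(C)(C)OO
Why: Selenium dioxide allylic oxidation (ene reaction followed by [2,3]-sigmatropic shift) of a trisubstituted olefin hydroxylates the methyl group trans to the chain, which fixes the 11E geometry, and the single olefin of 6 removes any site-selectivity question.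

Step 5
Reactants: 7 (E)-5-bromo-2-methylpent-2-en-1-ol
Product: 8 (E)-[(5-bromo-2-methylpent-2-en-1-yl)oxy](tert-butyl)dimethylsilane
Conditions: TBSCl, imidazole, CH2Cl2, 23 °C
Reagents that add atoms: tert-butyldimethylsilyl chloride, CC(C)(C)[Si](C)(C)Cl
Why: Silylation of the primary alcohol gives an allylic ether that palladium should not ionise in step 9 and that survives steps 6 to 11.

Step 6
Reactants: 8 (E)-[(5-bromo-2-methylpent-2-en-1-yl)oxy](tert-butyl)dimethylsilane; 9 ethyl (triphenylphosphoranylidene)acetate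
Product: 11 ethyl (E)-7-(tert-butyldimethylsilyloxy)-6-methyl-2-(triphenylphosphoranylidene)hept-5-enoate, via phosphonium bromide 10 (not isolated)
Conditions: NaI (10 mol%), MeCN, 80 °C; then 1 M NaOH, CH2Cl2, 0 °C
Reagents that add atoms: none
Why: C-Alkylation of the stabilised phosphorus ylide by the primary bromide (Finkelstein-assisted SN2) gives the phosphonium salt, which aqueous hydroxide deprotonates to the α-substituted ylide.

Step 7
Reactants: 12 neryl acetate, (Z)-3,7-dimethylocta-2,6-dien-1-yl acetate
Product: 14 (Z)-3-methyl-6-oxohex-2-en-1-yl acetate, via ozonide 13 (not isolated)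
Conditions: O3 (1.0 equiv), CH2Cl2, −78 °C; then Me2S, −78 → 23 °C
Reagents that add atoms: ozone, [O-][O+]=O
Why: Ozonolysis with reductive work-up should cleave the electron-rich terminal trisubstituted olefin ahead of the olefin deactivated by the allylic acetate, so that the Z geometry of C3=C4 is taken unchanged from nerol.

Step 8
Reactants: 14 (Z)-3-methyl-6-oxohex-2-en-1-yl acetate; 11 ethyl (E)-7-(tert-butyldimethylsilyloxy)-6-methyl-2-(triphenylphosphoranylidene)hept-5-enoate
Product: 15 ethyl (2E,6Z)-8-acetoxy-2-[(E)-5-(tert-butyldimethylsilyloxy)-4-methylpent-3-en-1-yl]-6-methylocta-2,6-dienoate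
Conditions: toluene, 80 °C
Reagents that add atoms: none
Why: Wittig olefination with an α-alkyl ester-stabilised ylide is strongly E-selective, placing the ester trans to C6 as the target requires at C7=C8.

Step 9
Reactants: 5 (S)-6-methylhept-5-en-1-yn-3-ol; 15 ethyl (2E,6Z)-8-acetoxy-2-[(E)-5-(tert-butyldimethylsilyloxy)-4-methylpent-3-en-1-yl]-6-methylocta-2,6-dienoate
Product: 17 ethyl (2E,6Z,9E,11S)-2-[(E)-5-(tert-butyldimethylsilyloxy)-4-methylpent-3-en-1-yl]-11-hydroxy-6,10,14-trimethylpentadeca-2,6,9,13-tetraenoate, via alkenylalane 16 (not isolated)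
Conditions: 5 (1.3 equiv), Me3Al (3.5 equiv), Cp2ZrCl2 (0.3 equiv), ClCH2CH2Cl, 0 → 23 °C; volatiles removed; then 15, Pd(PPh3)4 (5 mol%), THF, 23 °C
Reagents that add atoms: trimethylaluminium, C[Al](C)C
Why: Negishi zirconium-catalysed carboalumination adds methyl and aluminium syn across the terminal alkyne with methyl on the internal carbon, and palladium-catalysed allylation of the resulting alkenylalane at the primary terminus of the allylic acetate (alkenyl–allyl cross-coupling) should give the 1,4-diene with retention of both olefin geometries, the C16 centre and the allylic silyl ether being spectators.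

Step 10
Reactants: 17 ethyl (2E,6Z,9E,11S)-2-[(E)-5-(tert-butyldimethylsilyloxy)-4-methylpent-3-en-1-yl]-11-hydroxy-6,10,14-trimethylpentadeca-2,6,9,13-tetraenoate
Product: 19 ethyl (2E,6Z,9S,10E)-2-[(E)-5-(tert-butyldimethylsilyloxy)-4-methylpent-3-en-1-yl]-9-(2-methoxy-2-oxoethyl)-6,10,14-trimethylpentadeca-2,6,10,13-tetraenoate, via ketene acetal 18 (not isolated)
Conditions: MeC(OMe)3 (8 equiv), EtCO2H (10 mol%), xylenes, 135 °C, MeOH distilled off
Reagents that add atoms: trimethyl orthoacetate, CC(OC)(OC)OC
Why: Johnson–Claisen rearrangement through a chair in which the C17 methylene on C16 is equatorial should give the 15E olefin and transfer the (S) configuration of C16 suprafacially to C1, creating the C1–C14 bond with the configuration of the target (the descriptor at this carbon reads S here only because CH2CO2Me outranks C2).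

Step 11
Reactants: 19 ethyl (2E,6Z,9S,10E)-2-[(E)-5-(tert-butyldimethylsilyloxy)-4-methylpent-3-en-1-yl]-9-(2-methoxy-2-oxoethyl)-6,10,14-trimethylpentadeca-2,6,10,13-tetraenoate
Product: 20 the 9-(carboxymethyl) acid of 19 (ethyl enoate and silyl ether kept)
Conditions: LiOH·H2O (1.5 equiv), THF/H2O, 0 °C; then 1 M HCl to pH 3
Reagents that add atoms: lithium hydroxide, [Li+].[OH-]
Why: Saponification should discriminate the unhindered saturated methyl ester from the α-branched conjugated ethyl ester, and C1, being β to the carboxyl group, cannot epimerise.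

Step 12
Reactants: 20 the 9-(carboxymethyl) acid of 19
Product: 21 hydroxy acid, 20 with the C13 silyl ether cleaved to the primary (E)-allylic alcohol
Conditions: Bu4NF (3 equiv), THF, 0 → 23 °C; aq. NH4Cl
Reagents that add atoms: none
Why: Fluoride-induced desilylation frees the C13 allylic alcohol without affecting the ester, the acid or the olefins.

Step 13
Reactants: 21 hydroxy acid
Product: 23 acetoxy acid, 21 with the C13 alcohol as its acetate, via mixed anhydride 22 (not isolated)
Conditions: Ac2O (3 equiv), pyridine, CH2Cl2, 0 → 23 °C; then H2O/THF, 23 °C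
Reagents that add atoms: acetic anhydride, CC(=O)OC(C)=O
Why: Acetylation of the primary allylic alcohol installs the leaving group for nickel, and the mixed anhydride formed at the carboxyl group is returned to the acid by the aqueous hold.

Step 14
Reactants: 23 acetoxy acid
Product: 25 ethyl (1E,5Z,8R,11E)-5,11-dimethyl-8-[(2E)-6-methylhepta-2,5-dien-2-yl]cyclotetradeca-1,5,11-triene-1-carboxylate, via phthalimide ester 24 (not isolated)
Conditions: N-hydroxyphthalimide, DIC, DMAP (5 mol%), CH2Cl2, 23 °C; then syringe-pump addition (12 h) in DMA to NiBr2(MeOCH2CH2OMe) (30 mol%), 4,4′-di-tert-butyl-2,2′-bipyridine (36 mol%), Zn dust (4 equiv), DMA, 25 °C, 2 mM final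
Reagents that add atoms: none
Why: Proposed new method: zerovalent nickel should add oxidatively to the primary allylic acetate to give a syn-η3-allylnickel species, zinc reduces it to the monovalent allyl complex, and this transfers one electron to the N-acyloxyphthalimide, which loses phthalimide anion and CO2 to leave the primary C14 radical; the radical is captured at nickel and the trivalent alkyl(allyl)nickel eliminates reductively at the unsubstituted allyl terminus C13. The closest known reaction types are the intermolecular nickel-catalysed reductive coupling of alkyl halides with allylic acetates or carbonates and the nickel-catalysed reductive couplings of N-hydroxyphthalimide esters with aryl and alkenyl halides, both electrophile–electrophile unions. The step closes the 14-membered carbocycle C1–C14 end to end by C13–C14 reductive elimination at nickel, not by radical addition to an alkene. No new stereocentre forms, and C1, which is β to the radical centre, is not touched. The step needs ring closure over oligomerisation (slow addition keeps the substrate below the catalyst concentration), attack at C13 rather than C11 (C13 is the unsubstituted terminus and gives the unstrained 14-ring, C11 a 12-ring) and retention of the E C11=C12 geometry (the syn allyl formed from the E acetate should be trapped before syn/anti exchange through the secondary C11–Ni σ-form). The C14 radical has no 5-exo or 6-exo olefin in reach, because the E C15=C16 olefin forbids a six-membered closure onto C18, so it should live long enough to meet nickel.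

Step 15
Reactants: 25 ethyl (1E,5Z,8R,11E)-5,11-dimethyl-8-[(2E)-6-methylhepta-2,5-dien-2-yl]cyclotetradeca-1,5,11-triene-1-carboxylate
Product: 26 (1E,5Z,8R,11E)-5,11-dimethyl-8-[(2E)-6-methylhepta-2,5-dien-2-yl]cyclotetradeca-1,5,11-triene-1-carboxylic acid (CNP0112585.1)
Conditions: LiOH·H2O (10 equiv), THF/EtOH/H2O, 60 °C; then 1 M HCl to pH 3
Reagents that add atoms: lithium hydroxide, [Li+].[OH-]
Why: Saponification of the hindered conjugated ethyl ester with excess hydroxide gives the acid, no stereocentre or olefin geometry of the molecule being base-labile.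

**Compound list**

1 | 3-(trimethylsilyl)prop-2-ynal | C[Si](C)(C)C#CC=O | starting material
2 | O-diisopinocampheylboryl ether (borinate) of 3 | C=CC[C@H](OB([C@@H]1C[C@@H]2C[C@H]([C@H]1C)C2(C)C)[C@@H]1C[C@@H]2C[C@H]([C@H]1C)C2(C)C)C#C[Si](C)(C)C | intermediate (not isolated)
3 | (S)-1-(trimethylsilyl)hex-5-en-1-yn-3-ol | C=CC[C@H](O)C#C[Si](C)(C)C | intermediate
4 | (S)-6-methyl-1-(trimethylsilyl)hept-5-en-1-yn-3-ol | CC(C)=CC[C@H](O)C#C[Si](C)(C)C | intermediate
5 | (S)-6-methylhept-5-en-1-yn-3-ol | CC(C)=CC[C@H](O)C#C | intermediate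
6 | 5-bromo-2-methylpent-2-ene | CC(C)=CCCBr | starting material
7 | (E)-5-bromo-2-methylpent-2-en-1-ol | OC/C(C)=C/CCBr | intermediate
8 | (E)-[(5-bromo-2-methylpent-2-en-1-yl)oxy](tert-butyl)dimethylsilane | CC(C)(C)[Si](C)(C)OC/C(C)=C/CCBr | intermediate
9 | ethyl (triphenylphosphoranylidene)acetate | CCOC(=O)C=P(c1ccccc1)(c1ccccc1)c1ccccc1 | starting material
10 | [(E)-7-(tert-butyldimethylsilyloxy)-1-ethoxy-6-methyl-1-oxohept-5-en-2-yl]triphenylphosphonium bromide | CCOC(=O)C(CC/C=C(\C)CO[Si](C)(C)C(C)(C)C)[P+](c1ccccc1)(c1ccccc1)c1ccccc1.[Br-] | intermediate (not isolated)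
11 | ethyl (E)-7-(tert-butyldimethylsilyloxy)-6-methyl-2-(triphenylphosphoranylidene)hept-5-enoate | CCOC(=O)C(CC/C=C(\C)CO[Si](C)(C)C(C)(C)C)=P(c1ccccc1)(c1ccccc1)c1ccccc1 | intermediate
12 | neryl acetate, (Z)-3,7-dimethylocta-2,6-dien-1-yl acetate | CC(=O)OC/C=C(/C)CCC=C(C)C | starting material
13 | ozonide (3,3-dimethyl-1,2,4-trioxolane) of the 6,7-olefin of 12 | CC(=O)OC/C=C(/C)CCC1OOC(C)(C)O1 | intermediate (not isolated)
14 | (Z)-3-methyl-6-oxohex-2-en-1-yl acetate | CC(=O)OC/C=C(/C)CCC=O | intermediate
15 | ethyl (2E,6Z)-8-acetoxy-2-[(E)-5-(tert-butyldimethylsilyloxy)-4-methylpent-3-en-1-yl]-6-methylocta-2,6-dienoate | CC(=O)OC/C=C(/C)CC/C=C(/C(=O)OCC)CC/C=C(\C)CO[Si](C)(C)C(C)(C)C | intermediate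
16 | (S,E)-alkenyl(dimethyl)alane from 5, with the carbinol as its dimethylaluminium alkoxide | CC(C)=CC[C@H](O[Al](C)C)/C(C)=C/[Al](C)C | intermediate (not isolated)
17 | ethyl (2E,6Z,9E,11S)-2-[(E)-5-(tert-butyldimethylsilyloxy)-4-methylpent-3-en-1-yl]-11-hydroxy-6,10,14-trimethylpentadeca-2,6,9,13-tetraenoate | CC(C)=CC[C@H](O)/C(C)=C/C/C=C(/C)CC/C=C(/C(=O)OCC)CC/C=C(\C)CO[Si](C)(C)C(C)(C)C | intermediate
18 | 1-methoxyvinyl ether (mixed ketene acetal) of 17 | CC(C)=CC[C@H](OC(=C)OC)/C(C)=C/C/C=C(/C)CC/C=C(/C(=O)OCC)CC/C=C(\C)CO[Si](C)(C)C(C)(C)C | intermediate (not isolated)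
19 | ethyl (2E,6Z,9S,10E)-2-[(E)-5-(tert-butyldimethylsilyloxy)-4-methylpent-3-en-1-yl]-9-(2-methoxy-2-oxoethyl)-6,10,14-trimethylpentadeca-2,6,10,13-tetraenoate | CC(C)=CC/C=C(\C)[C@H](CC(=O)OC)C/C=C(/C)CC/C=C(/C(=O)OCC)CC/C=C(\C)CO[Si](C)(C)C(C)(C)C | intermediate
20 | 9-(carboxymethyl) acid corresponding to 19 (9S; ethyl enoate and silyl ether kept) | CC(C)=CC/C=C(\C)[C@H](CC(=O)O)C/C=C(/C)CC/C=C(/C(=O)OCC)CC/C=C(\C)CO[Si](C)(C)C(C)(C)C | intermediate
21 | hydroxy acid: 20 with the silyl ether cleaved to the primary (E)-allylic alcohol | CC(C)=CC/C=C(\C)[C@H](CC(=O)O)C/C=C(/C)CC/C=C(/C(=O)OCC)CC/C=C(\C)CO | intermediate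
22 | allylic acetate of 21 with the carboxyl group as its mixed acetic anhydride | CC(C)=CC/C=C(\C)[C@H](CC(=O)OC(C)=O)C/C=C(/C)CC/C=C(/C(=O)OCC)CC/C=C(\C)COC(C)=O | intermediate (not isolated)
23 | acetoxy acid: 21 with the C13 alcohol as its acetate | CC(C)=CC/C=C(\C)[C@H](CC(=O)O)C/C=C(/C)CC/C=C(/C(=O)OCC)CC/C=C(\C)COC(C)=O | intermediate
24 | N-acyloxyphthalimide (redox-active ester) of 23 | CC(C)=CC/C=C(\C)[C@H](CC(=O)ON1C(=O)c2ccccc2C1=O)C/C=C(/C)CC/C=C(/C(=O)OCC)CC/C=C(\C)COC(C)=O | intermediate (not isolated)
25 | ethyl (1E,5Z,8R,11E)-5,11-dimethyl-8-[(2E)-6-methylhepta-2,5-dien-2-yl]cyclotetradeca-1,5,11-triene-1-carboxylate | CC(C)=CC/C=C(\C)[C@H]1C/C=C(/C)CC/C=C(/C(=O)OCC)CC/C=C(\C)CC1 | intermediate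
26 | (1E,5Z,8R,11E)-5,11-dimethyl-8-[(2E)-6-methylhepta-2,5-dien-2-yl]cyclotetradeca-1,5,11-triene-1-carboxylic acid | CC(C)=CC/C=C(\C)[C@H]1C/C=C(/C)CC/C=C(/C(=O)O)CC/C=C(\C)CC1 | target

**Step count and risks**

Total step count: 15. Longest linear sequence: 11 steps (steps 4, 5, 6, 8, 9, 10, 11, 12, 13, 14, 15).

Steps most likely to fail:

1. Step 14 (Proposed new method). Intermolecular coupling may outrun ring closure and give oligomers. The C14 radical may be reduced before it reaches nickel. Syn/anti exchange of the allylnickel may erode the 11E geometry or lead to coupling at C11. Fallback by known chemistry, setting out from 17 and returning at 26: 17 is esterified with (4-tolylsulfonyl)acetic acid (DIC, DMAP) to the allylic tosylacetate F1. Decarboxylative Claisen rearrangement (N,O-bis(trimethylsilyl)acetamide, KOAc cat., toluene, 110 °C) should give, through the same chair, the homoallylic sulfone F2, with C1 and the 15E olefin set as in 19 and C14 carrying the sulfonyl group. Bu4NF gives the allylic alcohol F3, and MsCl/Et3N then LiBr gives the allylic bromide F4. Intramolecular SN2 alkylation of the sulfone-stabilised C14 carbanion at C13 (KN(SiMe3)2, THF, −78 → 0 °C, 2 mM) closes the ring to the macrocyclic sulfone F5 (C14 epimers). Saponification (LiOH) gives the sulfonyl acid F6, whose carboxylate should resist electron transfer. Buffered sodium amalgam (Na/Hg, Na2HPO4, MeOH, −20 °C) then cleaves the sulfone to give 26.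

2. Step 9. The excess alane may attack the ester groups or activate the allylic silyl ether. Transmetalation of the O-bound alkenylalane to palladium may be slow. The neryl-type allyl-palladium may isomerise from Z to E. Fallback, setting out from 5 and 15 and returning at 17: carboalumination of 5 followed by iodinolysis (I2, THF, −30 °C) gives the vinyl iodide (S,E)-1-iodo-2,6-dimethylhepta-1,5-dien-3-ol F7. Iodine–lithium exchange (t-BuLi, 3 equiv, Et2O, −78 °C) and Bu3SnCl give the alkenylstannane F8. A neutral Stille coupling of F8 with the allylic acetate 15 (Pd(dba)2, LiCl, DMF, 23 °C) then forms the C1–C2 bond in the absence of any alane and gives 17.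

3. Step 6. C-alkylation of the weakly nucleophilic stabilised ylide by the unactivated bromide may be slow, and O-alkylation or elimination to the diene may compete. Fallback, setting out from 8 and 14 and returning at 15: the much more nucleophilic sodium salt of triethyl phosphonoacetate (NaH, DMF, 60 °C) is alkylated by 8 to the phosphonate F9. A Horner–Wadsworth–Emmons reaction of F9 with aldehyde 14 (NaH, THF, 0 → 23 °C) gives 15 directly, the minor 7Z isomer being removed by chromatography.

Further compounds
F1 | step 14 | (4-tolylsulfonyl)acetate ester of 17 | CC(C)=CC[C@H](OC(=O)CS(=O)(=O)c1ccc(C)cc1)/C(C)=C/C/C=C(/C)CC/C=C(/C(=O)OCC)CC/C=C(\C)CO[Si](C)(C)C(C)(C)C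
F2 | step 14 | homoallylic sulfone: 19 with CH2SO2(4-tolyl) at C1 in place of CH2CO2Me, same configuration at C1 | CC(C)=CC/C=C(\C)[C@H](CS(=O)(=O)c1ccc(C)cc1)C/C=C(/C)CC/C=C(/C(=O)OCC)CC/C=C(\C)CO[Si](C)(C)C(C)(C)C
F3 | step 14 | allylic alcohol from F2 (silyl ether cleaved) | CC(C)=CC/C=C(\C)[C@H](CS(=O)(=O)c1ccc(C)cc1)C/C=C(/C)CC/C=C(/C(=O)OCC)CC/C=C(\C)CO
F4 | step 14 | (E)-allylic bromide from F3 | CC(C)=CC/C=C(\C)[C@H](CS(=O)(=O)c1ccc(C)cc1)C/C=C(/C)CC/C=C(/C(=O)OCC)CC/C=C(\C)CBr
F5 | step 14 | 25 bearing a 4-tolylsulfonyl group on C14 (epimers at C14) | CC(C)=CC/C=C(\C)[C@H]1C/C=C(/C)CC/C=C(/C(=O)OCC)CC/C=C(\C)CC1S(=O)(=O)c2ccc(C)cc2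
F6 | step 14 | 26 bearing a 4-tolylsulfonyl group on C14 (epimers at C14) | CC(C)=CC/C=C(\C)[C@H]1C/C=C(/C)CC/C=C(/C(=O)O)CC/C=C(\C)CC1S(=O)(=O)c2ccc(C)cc2
F7 | step 9 | (S,E)-1-iodo-2,6-dimethylhepta-1,5-dien-3-ol | CC(C)=CC[C@H](O)/C(C)=C/I
F8 | step 9 | (S,E)-2,6-dimethyl-1-(tributylstannyl)hepta-1,5-dien-3-ol | CC(C)=CC[C@H](O)/C(C)=C/[Sn](CCCC)(CCCC)CCCC
F9 | step 6 | ethyl (E)-7-(tert-butyldimethylsilyloxy)-2-(diethoxyphosphoryl)-6-methylhept-5-enoate | CCOC(=O)C(CC/C=C(\C)CO[Si](C)(C)C(C)(C)C)P(=O)(OCC)OCC
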